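**Retrosynthetic overview**
- The target is opened at the upper-unit C3–O bond and C4–H bond: both come from hydroboration–oxidation of a (2S)-4-aryl-2H-chromene, after which only global hydrogenolysis remains.
- The chromene pyran ring is closed by gold-catalysed 6-endo hydroarylation of an aryl propargyl ether whose alkyne already carries the flavonol (Sonogashira coupling with a flavonol 5-triflate).
- Key bond: the O1–C2 ether bond of the upper unit, formed enantioselectively by copper-catalysed propargylic etherification of a pyrogallol-derived phenol. This C–O bond sets the only reagent-controlled stereocentre; C3 and C4 are relayed from it.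
- The lower unit comes from quercetin: benzylation, C8 hydroxylation para to the 5-OH, benzylation of the new OH, and 5-O-triflation.
- Ring order: the lower pyranone ring is bought with quercetin; the upper pyran ring is closed last (step 9).

Assumption: the (R,R)-Ph-pybox–copper catalyst is taken to give the (S)-propargylic ether in step 3; if the sense of induction is the reverse, the (S,S)-ligand is used.

**Step 1**
Reactants: 1 pyrogallol
Product: 2 2,2-diphenyl-1,3-benzodioxol-4-ol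
Conditions: Ph2CCl2 (1.1 equiv), Ph2O, 170 °C
Reagents that add atoms: dichlorodiphenylmethane, ClC(Cl)(c1ccccc1)c1ccccc1
Why: Acetal formation between the gem-dichloride and two adjacent hydroxyls of pyrogallol gives the five-membered diphenylmethylene acetal and leaves one hydroxyl free.

**Step 2**
Reactants: 3 3,4-bis(benzyloxy)benzaldehyde
Product: 5 (±)-1-[3,4-bis(benzyloxy)phenyl]prop-2-yn-1-yl acetate, via bromomagnesium propargylic alkoxide 4 (not isolated)
Conditions: HC≡CMgBr, THF, 0 °C; then Ac2O, 0 °C to rt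
Reagents that add atoms: ethynylmagnesium bromide, C#C[Mg]Br; acetic anhydride, CC(=O)OC(C)=O
Why: Grignard 1,2-addition of the acetylide to the aldehyde and O-acetylation of the alkoxide in the same flask; the new centre is racemic and is reset in step 3.

**Step 3**
Reactants: 5 (±)-1-[3,4-bis(benzyloxy)phenyl]prop-2-yn-1-yl acetate; 2 2,2-diphenyl-1,3-benzodioxol-4-ol
Product: 6 (S)-4-{1-[3,4-bis(benzyloxy)phenyl]prop-2-yn-1-yloxy}-2,2-diphenyl-1,3-benzodioxole
Conditions: CuOTf·0.5C6H6 (5 mol %), (R,R)-Ph-pybox (10 mol %), iPr2NEt, 1,2-dichloroethane, −10 °C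
Reagents that add atoms: none
Why: Copper–pybox-catalysed enantioselective propargylic etherification: the copper acetylide of 5 ionises to a copper allenylidene and the phenoxide of 2 attacks the γ-carbon in the chiral pocket, so both enantiomers of 5 converge on the (S)-ether and the O1–C2 bond and its stereocentre are set.

**Step 4**
Reactants: 7 quercetin
Product: 8 3,7-bis(benzyloxy)-2-[3,4-bis(benzyloxy)phenyl]-5-hydroxy-4H-chromen-4-one
Conditions: BnBr (4.4 equiv), K2CO3, DMF, rt to 40 °C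
Reagents that add atoms: benzyl bromide, BrCc1ccccc1
Why: Williamson etherification of the four reactive hydroxyls; the 5-OH is hydrogen-bonded to the C4 carbonyl and stays free.

**Step 5**
Reactants: 8 3,7-bis(benzyloxy)-2-[3,4-bis(benzyloxy)phenyl]-5-hydroxy-4H-chromen-4-one
Product: 10 3,7-bis(benzyloxy)-2-[3,4-bis(benzyloxy)phenyl]-5,8-dihydroxy-4H-chromen-4-one, via potassium aryl 8-sulfate 9 (not isolated)
Conditions: K2S2O8, aq. KOH, pyridine, 0 °C to rt; then aq. HCl, Na2SO3, 80 °C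
Reagents that add atoms: potassium peroxodisulfate, [K+].[K+].[O-]S(=O)(=O)OOS(=O)(=O)[O-]
Why: Elbs persulfate oxidation: the 5-phenolate attacks the peroxide oxygen through C8, the only free carbon para to it, and the aryl sulfate is hydrolysed to the hydroquinone.

**Step 6**
Reactants: 10 3,7-bis(benzyloxy)-2-[3,4-bis(benzyloxy)phenyl]-5,8-dihydroxy-4H-chromen-4-one
Product: 11 3,7,8-tris(benzyloxy)-2-[3,4-bis(benzyloxy)phenyl]-5-hydroxy-4H-chromen-4-one
Conditions: BnBr (1.1 equiv), K2CO3, acetone, 50 °C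
Reagents that add atoms: benzyl bromide, BrCc1ccccc1
Why: Williamson etherification; the non-chelated 8-OH is alkylated while the chelated 5-OH is not.

**Step 7**
Reactants: 11 3,7,8-tris(benzyloxy)-2-[3,4-bis(benzyloxy)phenyl]-5-hydroxy-4H-chromen-4-one
Product: 12 3,7,8-tris(benzyloxy)-2-[3,4-bis(benzyloxy)phenyl]-4-oxo-4H-chromen-5-yl trifluoromethanesulfonate
Conditions: Tf2O, pyridine, CH2Cl2, 0 °C
Reagents that add atoms: trifluoromethanesulfonic anhydride, O=S(=O)(OS(=O)(=O)C(F)(F)F)C(F)(F)F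
Why: O-sulfonylation of the remaining phenol turns C5 into a cross-coupling site activated by the adjacent carbonyl.

**Step 8**
Reactants: 6 (S)-4-{1-[3,4-bis(benzyloxy)phenyl]prop-2-yn-1-yloxy}-2,2-diphenyl-1,3-benzodioxole; 12 3,7,8-tris(benzyloxy)-2-[3,4-bis(benzyloxy)phenyl]-4-oxo-4H-chromen-5-yl trifluoromethanesulfonate
Product: 13 3,7,8-tris(benzyloxy)-2-[3,4-bis(benzyloxy)phenyl]-5-{(3R)-3-[3,4-bis(benzyloxy)phenyl]-3-[(2,2-diphenyl-1,3-benzodioxol-4-yl)oxy]prop-1-yn-1-yl}-4H-chromen-4-one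
Conditions: Pd(PPh3)4 (5 mol %), CuI (10 mol %), Et3N, DMF, 60 °C
Reagents that add atoms: none
Why: Sonogashira coupling of the terminal alkyne with the electron-poor aryl triflate joins the two flavonoid halves; the stereocentre is not involved (the descriptor changes from S to R only because the alkyne now outranks the aryl group).

**Step 9**
Reactants: 13 3,7,8-tris(benzyloxy)-2-[3,4-bis(benzyloxy)phenyl]-5-{(3R)-3-[3,4-bis(benzyloxy)phenyl]-3-[(2,2-diphenyl-1,3-benzodioxol-4-yl)oxy]prop-1-yn-1-yl}-4H-chromen-4-one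
Product: 14 3,7,8-tris(benzyloxy)-2-[3,4-bis(benzyloxy)phenyl]-5-{(2S)-2-[3,4-bis(benzyloxy)phenyl]-7,8-(diphenylmethylenedioxy)-2H-chromen-4-yl}-4H-chromen-4-one
Conditions: [(2-biphenyl)P(tBu)2]Au(NCMe)SbF6 (5 mol %), 2,6-di-tert-butyl-4-methylpyridine (10 mol %), 4 Å MS, CH2Cl2, 0 °C to rt
Reagents that add atoms: none
Why: Proposed new method: monovalent gold π-activates the alkyne, the benzodioxole carbon ortho to the ether oxygen (and para to an acetal oxygen) attacks 6-endo-dig at the flavonol-bearing carbon, and rearomatisation with protodeauration gives the 2H-chromene with C2 untouched; capture of the alkyne by the neighbouring chromone carbonyl should be reversible because that pyrylium-type vinyl-gold has no proton to lose, and the hindered pyridine keeps acid from ionising the C2–O bond; the closest known reaction type is gold-catalysed intramolecular hydroarylation of aryl propargyl ethers to 2H-chromenes, not yet shown on an alkyne that bears a peri-carbonyl chromone next to an ionisable O-stereocentre.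

**Step 10**
Reactants: 14 3,7,8-tris(benzyloxy)-2-[3,4-bis(benzyloxy)phenyl]-5-{(2S)-2-[3,4-bis(benzyloxy)phenyl]-7,8-(diphenylmethylenedioxy)-2H-chromen-4-yl}-4H-chromen-4-one
Product: 16 3,7,8-tris(benzyloxy)-2-[3,4-bis(benzyloxy)phenyl]-5-{(2R,3S,4R)-2-[3,4-bis(benzyloxy)phenyl]-3-hydroxy-7,8-(diphenylmethylenedioxy)chroman-4-yl}-4H-chromen-4-one, via C3-alkylborane 15 (not isolated)
Conditions: BH3·SMe2, THF, 0 °C to rt; then 30% H2O2, 2 M NaOH, 0 °C
Reagents that add atoms: borane–dimethyl sulfide, C[S+](C)[BH3-] (boron is present in 15 only); hydrogen peroxide, OO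
Why: Hydroboration–oxidation: borane adds syn to the trisubstituted C3=C4 bond on the face opposite the C2 aryl group, boron to C3 and hydrogen to C4, and oxidation with retention gives the 2,3-trans-3,4-trans alcohol, so C3 (S) and C4 (R) are set by the C2 centre.

**Step 11**
Reactants: 16 3,7,8-tris(benzyloxy)-2-[3,4-bis(benzyloxy)phenyl]-5-{(2R,3S,4R)-2-[3,4-bis(benzyloxy)phenyl]-3-hydroxy-7,8-(diphenylmethylenedioxy)chroman-4-yl}-4H-chromen-4-one
Product: 17 2-(3,4-dihydroxyphenyl)-5-[(2R,3S,4R)-2-(3,4-dihydroxyphenyl)-3,7,8-trihydroxychroman-4-yl]-3,7,8-trihydroxy-4H-chromen-4-one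
Conditions: H2 (1 atm), Pd(OH)2/C, THF–MeOH, rt
Reagents that add atoms: none
Why: Hydrogenolysis removes the seven benzyl ethers and the diphenylmethylene acetal in one operation without touching the flavonol double bond or the three stereocentres.

**Compound list**
1 | pyrogallol | Oc1cccc(O)c1O | starting material
2 | 2,2-diphenyl-1,3-benzodioxol-4-ol | Oc1cccc2OC(c3ccccc3)(c3ccccc3)Oc12 | intermediate
3 | 3,4-bis(benzyloxy)benzaldehyde | O=Cc1ccc(OCc2ccccc2)c(OCc2ccccc2)c1 | starting material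
4 | bromomagnesium 1-[3,4-bis(benzyloxy)phenyl]prop-2-yn-1-olate (racemic) | C#CC(O[Mg]Br)c1ccc(OCc2ccccc2)c(OCc2ccccc2)c1 | intermediate
5 | (±)-1-[3,4-bis(benzyloxy)phenyl]prop-2-yn-1-yl acetate | CC(=O)OC(C#C)c1ccc(OCc2ccccc2)c(OCc2ccccc2)c1 | intermediate
6 | (S)-4-{1-[3,4-bis(benzyloxy)phenyl]prop-2-yn-1-yloxy}-2,2-diphenyl-1,3-benzodioxole | C#C[C@H](Oc1cccc2OC(c3ccccc3)(c3ccccc3)Oc12)c1ccc(OCc2ccccc2)c(OCc2ccccc2)c1 | intermediate
7 | quercetin | O=c1c(O)c(-c2ccc(O)c(O)c2)oc2cc(O)cc(O)c12 | starting material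
8 | 3,7-bis(benzyloxy)-2-[3,4-bis(benzyloxy)phenyl]-5-hydroxy-4H-chromen-4-one | O=c1c(OCc2ccccc2)c(-c2ccc(OCc3ccccc3)c(OCc3ccccc3)c2)oc2cc(OCc3ccccc3)cc(O)c12 | intermediate
9 | potassium 3,7-bis(benzyloxy)-2-[3,4-bis(benzyloxy)phenyl]-5-hydroxy-4-oxo-4H-chromen-8-yl sulfate | O=c1c(OCc2ccccc2)c(-c2ccc(OCc3ccccc3)c(OCc3ccccc3)c2)oc2c(OS(=O)(=O)[O-])c(OCc3ccccc3)cc(O)c12.[K+] | intermediate
10 | 3,7-bis(benzyloxy)-2-[3,4-bis(benzyloxy)phenyl]-5,8-dihydroxy-4H-chromen-4-one | O=c1c(OCc2ccccc2)c(-c2ccc(OCc3ccccc3)c(OCc3ccccc3)c2)oc2c(O)c(OCc3ccccc3)cc(O)c12 | intermediate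
11 | 3,7,8-tris(benzyloxy)-2-[3,4-bis(benzyloxy)phenyl]-5-hydroxy-4H-chromen-4-one | O=c1c(OCc2ccccc2)c(-c2ccc(OCc3ccccc3)c(OCc3ccccc3)c2)oc2c(OCc3ccccc3)c(OCc3ccccc3)cc(O)c12 | intermediate
12 | 3,7,8-tris(benzyloxy)-2-[3,4-bis(benzyloxy)phenyl]-4-oxo-4H-chromen-5-yl trifluoromethanesulfonate | O=c1c(OCc2ccccc2)c(-c2ccc(OCc3ccccc3)c(OCc3ccccc3)c2)oc2c(OCc3ccccc3)c(OCc3ccccc3)cc(OS(=O)(=O)C(F)(F)F)c12 | intermediate
13 | 3,7,8-tris(benzyloxy)-2-[3,4-bis(benzyloxy)phenyl]-5-{(3R)-3-[3,4-bis(benzyloxy)phenyl]-3-[(2,2-diphenyl-1,3-benzodioxol-4-yl)oxy]prop-1-yn-1-yl}-4H-chromen-4-one | O=c1c(OCc2ccccc2)c(-c2ccc(OCc3ccccc3)c(OCc3ccccc3)c2)oc2c(OCc3ccccc3)c(OCc3ccccc3)cc(C#C[C@H](Oc3cccc4OC(c5ccccc5)(c5ccccc5)Oc34)c3ccc(OCc4ccccc4)c(OCc4ccccc4)c3)c12 | intermediate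
14 | 3,7,8-tris(benzyloxy)-2-[3,4-bis(benzyloxy)phenyl]-5-{(2S)-2-[3,4-bis(benzyloxy)phenyl]-7,8-(diphenylmethylenedioxy)-2H-chromen-4-yl}-4H-chromen-4-one | O=c1c(OCc2ccccc2)c(-c2ccc(OCc3ccccc3)c(OCc3ccccc3)c2)oc2c(OCc3ccccc3)c(OCc3ccccc3)cc(C3=C[C@@H](c4ccc(OCc5ccccc5)c(OCc5ccccc5)c4)Oc4c3ccc3OC(c5ccccc5)(c5ccccc5)Oc43)c12 | intermediate
15 | 3,7,8-tris(benzyloxy)-2-[3,4-bis(benzyloxy)phenyl]-5-{(2S,3S,4R)-3-boranyl-2-[3,4-bis(benzyloxy)phenyl]-7,8-(diphenylmethylenedioxy)chroman-4-yl}-4H-chromen-4-one | O=c1c(OCc2ccccc2)c(-c2ccc(OCc3ccccc3)c(OCc3ccccc3)c2)oc2c(OCc3ccccc3)c(OCc3ccccc3)cc([C@@H]3c4ccc5OC(c6ccccc6)(c6ccccc6)Oc5c4O[C@H](c4ccc(OCc5ccccc5)c(OCc5ccccc5)c4)[C@H]3B)c12 | intermediate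
16 | 3,7,8-tris(benzyloxy)-2-[3,4-bis(benzyloxy)phenyl]-5-{(2R,3S,4R)-2-[3,4-bis(benzyloxy)phenyl]-3-hydroxy-7,8-(diphenylmethylenedioxy)chroman-4-yl}-4H-chromen-4-one | O=c1c(OCc2ccccc2)c(-c2ccc(OCc3ccccc3)c(OCc3ccccc3)c2)oc2c(OCc3ccccc3)c(OCc3ccccc3)cc([C@@H]3c4ccc5OC(c6ccccc6)(c6ccccc6)Oc5c4O[C@H](c4ccc(OCc5ccccc5)c(OCc5ccccc5)c4)[C@H]3O)c12 | intermediate
17 | 2-(3,4-dihydroxyphenyl)-5-[(2R,3S,4R)-2-(3,4-dihydroxyphenyl)-3,7,8-trihydroxychroman-4-yl]-3,7,8-trihydroxy-4H-chromen-4-one | O=c1c(O)c(-c2ccc(O)c(O)c2)oc2c(O)c(O)cc([C@@H]3c4ccc(O)c(O)c4O[C@H](c4ccc(O)c(O)c4)[C@H]3O)c12 | target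

**Step count and risks**
Total steps: 11. Longest linear sequence: 8 (steps 4 to 11, from quercetin); the upper-unit branch (steps 1 to 3) joins at step 8.

Three steps most likely to fail:

Step 9 (the proposed new step). The ring closure may be diverted by the neighbouring carbonyl, go 5-exo, or erode the C2 configuration. The fallback closes the pyran ring before the two halves are joined, using known chemistry; it sets out from 6 and 12 and comes back at 14. Alkyne 6 is iodinated (N-iodosuccinimide, AgNO3 cat., acetone) to (R)-4-{1-[3,4-bis(benzyloxy)phenyl]-3-iodoprop-2-yn-1-yloxy}-2,2-diphenyl-1,3-benzodioxole F4. F4 undergoes the known gold-catalysed 6-endo hydroarylation of 1-iodoalkynes without halide shift ([(2,4-tBu2C6H3O)3P]AuNTf2, dioxane; the ligand must be confirmed) to give (2S)-2-[3,4-bis(benzyloxy)phenyl]-4-iodo-7,8-(diphenylmethylenedioxy)-2H-chromene F5. Triflate 12 is converted by Miyaura borylation (B2pin2, Pd(dppf)Cl2, KOAc, dioxane) into 3,7,8-tris(benzyloxy)-2-[3,4-bis(benzyloxy)phenyl]-5-(4,4,5,5-tetramethyl-1,3,2-dioxaborolan-2-yl)-4H-chromen-4-one F6. Suzuki–Miyaura coupling of F5 with F6 (Pd(PPh3)4, K3PO4, dioxane–water) gives 14.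

Step 3. The electron-rich ester may ionise without the catalyst (lower ee), or the phenol may react through carbon. The fallback sets the centre by carbonyl addition and then inverts it; it sets out from 3 and 2 and comes back at 6. Aldehyde 3 is alkynylated with ethynyltrimethylsilane (Et2Zn, Ti(OiPr)4, the BINOL enantiomer that gives the S alcohol, toluene) to (S)-1-[3,4-bis(benzyloxy)phenyl]-3-(trimethylsilyl)prop-2-yn-1-ol F1. Mitsunobu etherification with phenol 2 (PPh3, diisopropyl azodicarboxylate, toluene, −20 °C) proceeds with inversion to (R)-4-{1-[3,4-bis(benzyloxy)phenyl]-3-(trimethylsilyl)prop-2-yn-1-yloxy}-2,2-diphenyl-1,3-benzodioxole F2. K2CO3 in MeOH removes the silyl group and gives 6.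

Step 5. Elbs oxidations are low-yielding, and the lipophilic substrate dissolves poorly in aqueous alkali. The fallback goes through a quinone instead of a sulfate ester; it sets out from 8 and comes back at 10. Phenol 8 is oxidised with Fremy's salt ON(SO3K)2 (KH2PO4 buffer, acetone–water) to 3,7-bis(benzyloxy)-2-[3,4-bis(benzyloxy)phenyl]-4H-chromene-4,5,8-trione F3, which is reduced with Na2S2O4 (EtOAc–water) to hydroquinone 10.

**Further compounds**
F1 | step 3 | (S)-1-[3,4-bis(benzyloxy)phenyl]-3-(trimethylsilyl)prop-2-yn-1-ol | O[C@H](C#C[Si](C)(C)C)c1ccc(OCc2ccccc2)c(OCc2ccccc2)c1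
F2 | step 3 | (R)-4-{1-[3,4-bis(benzyloxy)phenyl]-3-(trimethylsilyl)prop-2-yn-1-yloxy}-2,2-diphenyl-1,3-benzodioxole | C[Si](C)(C)C#C[C@H](Oc1cccc2OC(c3ccccc3)(c3ccccc3)Oc12)c1ccc(OCc2ccccc2)c(OCc2ccccc2)c1
F3 | step 5 | 3,7-bis(benzyloxy)-2-[3,4-bis(benzyloxy)phenyl]-4H-chromene-4,5,8-trione | O=C1C(OCc2ccccc2)=C(c2ccc(OCc3ccccc3)c(OCc3ccccc3)c2)OC2=C1C(=O)C=C(OCc1ccccc1)C2=O
F4 | step 9 | (R)-4-{1-[3,4-bis(benzyloxy)phenyl]-3-iodoprop-2-yn-1-yloxy}-2,2-diphenyl-1,3-benzodioxole | IC#C[C@H](Oc1cccc2OC(c3ccccc3)(c3ccccc3)Oc12)c1ccc(OCc2ccccc2)c(OCc2ccccc2)c1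
F5 | step 9 | (2S)-2-[3,4-bis(benzyloxy)phenyl]-4-iodo-7,8-(diphenylmethylenedioxy)-2H-chromene | IC1=C[C@@H](c2ccc(OCc3ccccc3)c(OCc3ccccc3)c2)Oc2c1ccc1OC(c3ccccc3)(c3ccccc3)Oc21
F6 | step 9 | 3,7,8-tris(benzyloxy)-2-[3,4-bis(benzyloxy)phenyl]-5-(4,4,5,5-tetramethyl-1,3,2-dioxaborolan-2-yl)-4H-chromen-4-one | O=c1c(OCc2ccccc2)c(-c2ccc(OCc3ccccc3)c(OCc3ccccc3)c2)oc2c(OCc3ccccc3)c(OCc3ccccc3)cc(B3OC(C)(C)C(C)(C)O3)c12
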